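## Retrosynthetic overview

Numbering (3,7-dioxabicyclo[3.3.0]octane): C1 carbinol bridgehead, C2 guaiacyl carbon, O3, C4, C5 CH bridgehead, C6 veratryl carbon, O7, C8. Ring A = C1-C2-O3-C4-C5; ring B = C5-C6-O7-C8-C1.
Endgame: fluoride desilylation, preceded by hydroboration–oxidation of a ring-fusion enol ether C1=C8, which installs the tertiary C1–OH from the convex face.
Ring B is never closed directly as a five-membered ring. It is first laid down as the cyclopropane C1–C5–C6 of a 3-oxabicyclo[3.1.0]hexane-1-carbaldehyde and is then enlarged by C8 and O7 in a Cloke–Wilson rearrangement (C1–C6 broken, C6–O7 made).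
Enabling feature: the C1–C6 bond of that cyclopropane is a vicinal donor–acceptor bond (electron-rich veratryl on C6, formyl C8=O7 on C1), and the rigid ring A holds the formyl oxygen next to C6.
Ring A and the cyclopropane form together from an acyclic 1,6-enyne ether by Au-catalysed oxidative cyclisation. The enyne comes from a Williamson union of an (S)-aryl propargylic alcohol (catalytic asymmetric alkynylation of O-TIPS-vanillin, the only external source of chirality) with 3,4-dimethoxycinnamyl bromide.

Key step: step 8

Assumption: (S,S)-ProPhenol is taken to give the configuration drawn for the carbinol of step 2. If the sense of induction is the opposite, the equally available (R,R)-ligand is used and nothing else changes.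

## Route

Step 1
Reactants: 1 vanillin
Product: 2 3-methoxy-4-(triisopropylsilyloxy)benzaldehyde
Conditions: TIPSCl (1.1 equiv), imidazole (2 equiv), DMF, rt
Reagents that add atoms: triisopropylsilyl chloride, CC(C)[Si](Cl)(C(C)C)C(C)C
Why: Imidazole-promoted silylation of the phenol, chosen because the hindered aryl TIPS ether should survive carbonate, alkoxide, gold, Lewis acid and borane and later leaves with fluoride without touching a benzylic C–O bond.

Step 2
Reactants: 2 3-methoxy-4-(triisopropylsilyloxy)benzaldehyde; 3 trimethylsilylacetylene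
Product: 5 (R)-1-[3-methoxy-4-(triisopropylsilyloxy)phenyl]-3-(trimethylsilyl)prop-2-yn-1-ol, via alkynylzinc 4 (not isolated)
Conditions: Me2Zn (3 equiv), (S,S)-ProPhenol (10 mol %), Ph3P=O (20 mol %), toluene, 0 °C; aq NH4Cl
Reagents that add atoms: none
Why: Dinuclear zinc ProPhenol-catalysed enantioselective alkynylation of an aromatic aldehyde, in which the chiral Zn2 pocket binds aldehyde and alkynylzinc 4 side by side and delivers the alkynyl group to one carbonyl face, so that the catalyst sets C2, the only stereocentre that comes from an external source.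

Step 3
Reactants: 5 (R)-TMS-propargylic alcohol
Product: 6 (S)-1-[3-methoxy-4-(triisopropylsilyloxy)phenyl]prop-2-yn-1-ol
Conditions: K2CO3 (0.2 equiv), MeOH, 0 °C
Reagents that add atoms: none
Why: Carbonate-catalysed methanolysis of the C(sp)–Si bond, far faster than attack on the hindered aryl O–TIPS group, leaves C2 untouched (the descriptor changes from R to S only because the CIP ranks of alkynyl and aryl swap).

Step 4
Reactants: 7 methyl (E)-3-(3,4-dimethoxyphenyl)acrylate
Product: 8 (E)-3-(3,4-dimethoxyphenyl)prop-2-en-1-ol
Conditions: DIBAL-H (2.2 equiv), CH2Cl2, −78 → 0 °C; aq Rochelle salt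
Reagents that add atoms: none
Why: DIBAL-H reduces the conjugated ester by two 1,2-hydride additions and leaves the E-alkene in place.

Step 5
Reactants: 8 (E)-3-(3,4-dimethoxyphenyl)prop-2-en-1-ol
Product: 9 (E)-3,4-dimethoxycinnamyl bromide
Conditions: PBr3 (0.4 equiv), Et2O, 0 °C; used crude at once
Reagents that add atoms: phosphorus tribromide, BrP(Br)Br
Why: Bromination of the primary allylic alcohol through its phosphite ester (SN2), run cold and used at once because the electron-rich cinnamyl bromide ionises easily.

Step 6
Reactants: 6 (S)-propargylic alcohol; 9 (E)-3,4-dimethoxycinnamyl bromide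
Product: 10 (S)-1-[3-methoxy-4-(triisopropylsilyloxy)phenyl]prop-2-ynyl (E)-3,4-dimethoxycinnamyl ether (1,6-enyne)
Conditions: NaH (1.1 equiv), THF, 0 °C; then 9, Bu4NI (10 mol %), 0 °C → rt
Reagents that add atoms: none
Why: Williamson ether synthesis, SN2 of the sodium alkoxide at the primary allylic carbon with iodide catalysis, in which the C2–O bond is never broken, so that the configuration at C2 and the E geometry are both kept.

Step 7
Reactants: 10 enyne ether
Product: 11 (1R,2R,5R,6S)-6-(3,4-dimethoxyphenyl)-2-[3-methoxy-4-(triisopropylsilyloxy)phenyl]-3-oxabicyclo[3.1.0]hexane-1-carbaldehyde (veratryl exo on the cyclopropane, trans to C4 and cis to CHO; C2 aryl anti to the cyclopropane)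
Conditions: IPrAuCl (5 mol %), AgSbF6 (5 mol %), Ph2SO (2 equiv), CH2Cl2, 0 °C → rt
Reagents that add atoms: diphenyl sulfoxide, O=S(c1ccccc1)c1ccccc1
Why: Gold(I)-catalysed oxidative cyclisation of a 1,6-enyne, in which 5-exo-dig attack of the cinnamyl alkene on the Au-bound terminal alkyne gives a cyclopropyl gold carbene (carbene carbon C8) that takes an oxygen atom from Ph2SO, the E geometry being carried into the trans C4/veratryl relation at C5/C6 and the C2 centre steering the alkene face, because allylic 1,3-strain with the LAu–C8 unit puts H-2 in the alkenyl-gold plane and the aryl group on the side away from the incoming C5=C6, hence anti to the new cyclopropane.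

Step 8
Reactants: 11 cyclopropanecarbaldehyde
Product: 12 (2R,5R,6S)-6-(3,4-dimethoxyphenyl)-2-[3-methoxy-4-(triisopropylsilyloxy)phenyl]-3,7-dioxabicyclo[3.3.0]oct-1(8)-ene
Conditions: Sc(OTf)3 (5 mol %), 4 Å MS, CH2Cl2 (0.02 M), −20 °C → rt; Et3N quench, base-washed silica
Reagents that add atoms: none
Why: The Lewis acid binds the formyl oxygen and the push–pull C1–C6 bond heterolyses to a zwitterion made of a 3,4-dimethoxybenzylic cation at C6 and a scandium enolate C1=C8–O7, after which O7 captures C6; this is the Cloke–Wilson cyclopropyl-carbonyl to 2,3-dihydrofuran rearrangement, known for donor–acceptor cyclopropyl ketones and carbaldehydes, and it enlarges the three-membered ring C1–C5–C6 by the two atoms C8 and O7. Ring B closes by 5-(enolendo) O-alkylation, the mode in which an enolate reacts through the in-plane lone pair of oxygen and not through carbon, so that C-closure only regenerates 11 whereas O-closure releases the cyclopropane strain (about 27 kcal/mol), which pays for the change from C=O to an enol ether. The only new stereocentre is C6: O7 enters on the side from which C1 leaves (formal retention, least motion in the contact zwitterion), which places the veratryl group trans to C4 on the convex face, also the thermodynamically preferred exo position, so that any C6 epimer of 11 should converge on the same product, while C2 and C5 are not touched and the C1 centre is deliberately erased. The selectivity needed is cleavage of C1–C6 and not of C1–C5 or C5–C6, secured because only C1–C6 carries a donor and an acceptor on its two ends, and closure before loss of H-5 (styrene formation), secured by ring A, which holds O7 within bonding distance of C6. Low temperature, sieves, dilution and the amine quench protect the acid-labile enol ether and the benzylic C2–O3 bond. In one isomerisation the step delivers the complete 2,6-diaryl-3,7-dioxabicyclo[3.3.0]octane skeleton and leaves C1=C8 polarised for oxygenation at the hindered C1.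

Step 9
Reactants: 12 bicyclic enol ether
Product: 14 (1S,2R,5R,6S)-6-(3,4-dimethoxyphenyl)-2-[3-methoxy-4-(triisopropylsilyloxy)phenyl]-3,7-dioxabicyclo[3.3.0]octan-1-ol, via tertiary alkylborane 13 (not isolated)
Conditions: BH3·THF (1.5 equiv), THF, 0 °C; then 30% H2O2, 1 M NaOH, 0 °C
Reagents that add atoms: borane–tetrahydrofuran, [BH3-][O+]1CCCC1 (boron of 13; only H stays in 14); hydrogen peroxide, OO (oxygen at C1)
Why: Hydroboration–oxidation of a cyclic enol ether, in which the O7 lone pair (helped by the inductive pull of O3) polarises C1=C8 so that boron goes to the β-carbon C1 in spite of its substitution, H and B add syn from the convex face syn to H-5 because attack from the other face would build a trans-fused bicyclo[3.3.0]octane, and oxidation with retention turns the C–B bond into the (1S)-carbinol cis to H-5 and to both aryl groups.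

Step 10
Reactants: 14 O-TIPS ether of the target
Product: 15 (1S,2R,5R,6S)-6-(3,4-dimethoxyphenyl)-2-(4-hydroxy-3-methoxyphenyl)-3,7-dioxabicyclo[3.3.0]octan-1-ol (target)
Conditions: TBAF (1.1 equiv), AcOH (1.1 equiv), THF, 0 °C
Reagents that add atoms: none
Why: Fluoride cleaves the Si–O bond of the aryl silyl ether, and the acetic acid buffer keeps the phenol protonated so that no para-quinone methide can form and epimerise C2.

## Compound list

1 | vanillin | COc1cc(C=O)ccc1O | starting material
2 | 3-methoxy-4-(triisopropylsilyloxy)benzaldehyde | COc1cc(C=O)ccc1O[Si](C(C)C)(C(C)C)C(C)C | intermediate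
3 | trimethylsilylacetylene | C#C[Si](C)(C)C | starting material
4 | methyl[(trimethylsilyl)ethynyl]zinc | C[Zn]C#C[Si](C)(C)C | intermediate
5 | (R)-1-[3-methoxy-4-(triisopropylsilyloxy)phenyl]-3-(trimethylsilyl)prop-2-yn-1-ol | COc1cc([C@H](C#C[Si](C)(C)C)O)ccc1O[Si](C(C)C)(C(C)C)C(C)C | intermediate
6 | (S)-1-[3-methoxy-4-(triisopropylsilyloxy)phenyl]prop-2-yn-1-ol | COc1cc([C@H](C#C)O)ccc1O[Si](C(C)C)(C(C)C)C(C)C | intermediate
7 | methyl (E)-3-(3,4-dimethoxyphenyl)acrylate | COC(=O)/C=C/c1ccc(OC)c(OC)c1 | starting material
8 | (E)-3-(3,4-dimethoxyphenyl)prop-2-en-1-ol | OC/C=C/c1ccc(OC)c(OC)c1 | intermediate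
9 | (E)-3,4-dimethoxycinnamyl bromide | BrC/C=C/c1ccc(OC)c(OC)c1 | intermediate
10 | (S)-1-arylprop-2-ynyl (E)-3,4-dimethoxycinnamyl ether (1,6-enyne) | COc1cc([C@H](C#C)OC/C=C/c2ccc(OC)c(OC)c2)ccc1O[Si](C(C)C)(C(C)C)C(C)C | intermediate
11 | (1R,2R,5R,6S)-2,6-diaryl-3-oxabicyclo[3.1.0]hexane-1-carbaldehyde | O=C[C@@]12[C@@H](c3ccc(O[Si](C(C)C)(C(C)C)C(C)C)c(OC)c3)OC[C@@H]1[C@H]2c1ccc(OC)c(OC)c1 | intermediate
12 | (2R,5R,6S)-2,6-diaryl-3,7-dioxabicyclo[3.3.0]oct-1(8)-ene | COc1cc([C@H]2OC[C@@H]3[C@@H](c4ccc(OC)c(OC)c4)OC=C23)ccc1O[Si](C(C)C)(C(C)C)C(C)C | intermediate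
13 | C1-boryl-2,6-diaryl-3,7-dioxabicyclo[3.3.0]octane (drawn as RBH2) | COc1cc([C@H]2OC[C@@H]3[C@@H](c4ccc(OC)c(OC)c4)OC[C@]23B)ccc1O[Si](C(C)C)(C(C)C)C(C)C | intermediate
14 | O-TIPS ether of the target, (1S,2R,5R,6S) | COc1cc([C@H]2OC[C@@H]3[C@@H](c4ccc(OC)c(OC)c4)OC[C@]23O)ccc1O[Si](C(C)C)(C(C)C)C(C)C | intermediate
15 | (1S,2R,5R,6S)-6-(3,4-dimethoxyphenyl)-2-(4-hydroxy-3-methoxyphenyl)-3,7-dioxabicyclo[3.3.0]octan-1-ol | COc1cc([C@H]2OC[C@@H]3[C@@H](c4ccc(OC)c(OC)c4)OC[C@]23O)ccc1O | target

## Step count

Total step count: 10.
Longest linear sequence: 8 steps (1 → 2 → 5 → 6 → 10 → 11 → 12 → 14 → 15).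

## Steps most likely to fail

**Step 7.**
- The enyne may close in the 6-endo mode that oxygen-tethered enynes are prone to.
- The sulfoxide may add to the benzylic end of the delocalised cation instead of the carbene carbon.
- The C2 centre may steer the alkene face poorly.

The fallback sets out from 10 and replaces π-acid catalysis by a ruthenium-carbene bicyclisation. Cp*RuCl(cod) (5 mol %) and trimethylsilyldiazomethane in Et2O convert allyl propargyl ethers with a terminal alkyne into 1-alkenyl-3-oxabicyclo[3.1.0]hexanes. Here this should give the (Z)-2-(trimethylsilyl)vinyl-substituted bicycle F1. Lemieux–Johnson cleavage of the vinylsilane (catalytic OsO4, NaIO4, 2,6-lutidine, dioxane–water) then comes back to the route at 11.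

**Step 8.**
- The ring-opened zwitterion may lose H-5 and end as a styrene.
- The equilibrium may stop short of full conversion because the product carries a ring-fusion double bond.
- The Lewis acid may hydrolyse or oligomerise the enol ether, or ionise the C2–O3 bond.

The fallback sets out from 11 and expands the same cyclopropane at the carboxylic acid level, where closure gives a lactone and is irreversible.
- Pinnick oxidation (NaClO2, NaH2PO4, 2-methyl-2-butene, t-BuOH–water) gives the cyclopropanecarboxylic acid F2.
- TfOH (5 mol %) in CH2Cl2 at 0 °C opens the donor–acceptor bond and closes the cis-fused γ-lactone F3, with the veratryl group exo.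
- KHMDS followed by 2-(phenylsulfonyl)-3-phenyloxaziridine at −78 °C hydroxylates the lactone enolate on the convex face to give the α-hydroxy lactone F4.
- DIBAL-H at −78 °C gives the lactol F5.
- Et3SiH/BF3·OEt2 at −78 °C removes the anomeric hydroxyl and comes back to the route at 14.

**Step 9.**
- Boron may be placed on the less hindered C8.
- The tertiary β-alkoxyborane may eliminate with opening of ring A or B.
- Access to the convex face may be slowed by the neighbouring aryl group on C2.

The fallback sets out from 12 and brings the oxygen in as an electrophile, so that the regiochemistry no longer depends on the borane. m-CPBA with NaHCO3 in CH2Cl2–MeOH at −20 °C should form the labile convex-face 1,8-epoxide F6. Methanol opens it at C8 in the same flask to give the 1-hydroxy-8-methoxy acetal F7. Et3SiH/BF3·OEt2 at −78 °C then reduces the acetal carbon and comes back to the route at 14.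

## Further compounds

F1 | step 7 | (1S,2R,5R,6S)-2,6-diaryl-1-[(Z)-2-(trimethylsilyl)vinyl]-3-oxabicyclo[3.1.0]hexane | C[Si](C)(C)/C=C\[C@@]12[C@@H](c3ccc(O[Si](C(C)C)(C(C)C)C(C)C)c(OC)c3)OC[C@@H]1[C@H]2c1ccc(OC)c(OC)c1
F2 | step 8 | 2,6-diaryl-3-oxabicyclo[3.1.0]hexane-1-carboxylic acid | OC(=O)[C@@]12[C@@H](c3ccc(O[Si](C(C)C)(C(C)C)C(C)C)c(OC)c3)OC[C@@H]1[C@H]2c1ccc(OC)c(OC)c1
F3 | step 8 | 2,6-diaryl-3,7-dioxabicyclo[3.3.0]octan-8-one (cis-fused, both aryl groups exo) | COc1cc([C@H]2OC[C@@H]3[C@@H](c4ccc(OC)c(OC)c4)OC(=O)[C@H]23)ccc1O[Si](C(C)C)(C(C)C)C(C)C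
F4 | step 8 | 1-hydroxy-2,6-diaryl-3,7-dioxabicyclo[3.3.0]octan-8-one | COc1cc([C@H]2OC[C@@H]3[C@@H](c4ccc(OC)c(OC)c4)OC(=O)[C@]23O)ccc1O[Si](C(C)C)(C(C)C)C(C)C
F5 | step 8 | 2,6-diaryl-3,7-dioxabicyclo[3.3.0]octane-1,8-diol (lactol, anomers) | COc1cc([C@H]2OC[C@@H]3[C@@H](c4ccc(OC)c(OC)c4)OC(O)[C@]23O)ccc1O[Si](C(C)C)(C(C)C)C(C)C
F6 | step 9 | 1,8-epoxy-2,6-diaryl-3,7-dioxabicyclo[3.3.0]octane (epoxide on the convex face) | COc1cc([C@H]2OC[C@@H]3[C@@H](c4ccc(OC)c(OC)c4)O[C@H]5O[C@@]235)ccc1O[Si](C(C)C)(C(C)C)C(C)C
F7 | step 9 | 8-methoxy-2,6-diaryl-3,7-dioxabicyclo[3.3.0]octan-1-ol (anomers) | COc1cc([C@H]2OC[C@@H]3[C@@H](c4ccc(OC)c(OC)c4)OC(OC)[C@]23O)ccc1O[Si](C(C)C)(C(C)C)C(C)C
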